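**Strategy.** The C40 chain is cut at both C11=C12 bonds into the C10 dialdehyde and two copies of one C15 triol phosphonium salt. After the first coupling, acid closes O5' onto C8' to make the dihydrofuran, so both carbocycles share one origin: (4R)-4-silyloxy-2,2,6-trimethylcyclohexanone. This ketone is reached by one-carbon ring enlargement: the C5'–C6' bond is formed by inserting the CH(CH3) unit (C5' with C18') between the carbonyl carbon (C6') and the only α-methylene of (S)-4-silyloxy-2,2-dimethylcyclopentanone with diazoethane. The step exploits the ketone-level C6' flanked by quaternary C1' and methyl-bearing C5', which makes the insertion regiochemically unambiguous.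

Key step: step 4

Remark: 1, 9, 18 and the reagents are taken as commercial (diazoethane is made fresh from commercial N-ethyl-N-nitrosourea); 6 is carried as both C6 epimers because that centre is erased in step 5; atoms are cited by carotenoid numbering, primes marking the dihydrofuran half.

Step 1
Reactants: 1 2,2-dimethylcyclopentan-1-one
Product: 2 5,5-dimethylcyclopent-2-en-1-one
Conditions: IBX (1.5 equiv), DMSO, 70 °C
Reagents that add atoms: none
Why: IBX-mediated α,β-dehydrogenation of a ketone can occur only toward the single enolisable side, so one enone should form and no stereocentre is involved.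

Step 2
Reactants: 2 5,5-dimethylcyclopent-2-en-1-one
Product: 4 (4S)-4-hydroxy-2,2-dimethylcyclopentan-1-one, via β-boryl ketone 3 (not isolated)
Conditions: B2pin2, CuCl (3 mol%), NaOt-Bu (6 mol%), (R,R)-QuinoxP* (or its antipode, whichever gives the S boronate), MeOH, THF, rt; then 30% H2O2, aq. NaHCO3, 0 °C
Reagents that add atoms: bis(pinacolato)diboron, CC1(C)OB(OC1(C)C)B1OC(C)(C)C(C)(C)O1 (boron present only in 3); hydrogen peroxide, OO
Why: Copper-catalysed asymmetric conjugate borylation of the enone sets the carbinol stereocentre by ligand-controlled facial selection, and the C–B bond is then oxidised with retention to the (S)-β-hydroxy ketone.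

Step 3
Reactants: 4 (4S)-4-hydroxy-2,2-dimethylcyclopentan-1-one
Product: 5 (4S)-4-[(tert-butyldimethylsilyl)oxy]-2,2-dimethylcyclopentan-1-one
Conditions: TBSCl, imidazole, DMF, rt
Reagents that add atoms: tert-butyldimethylsilyl chloride, CC(C)(C)[Si](C)(C)Cl
Why: Imidazole-promoted silylation masks the β-hydroxyl so that it is neither O-alkylated by the diazoalkane nor eliminated in the later base steps, and no stereocentre is touched.

Step 4
Reactants: 5 (4S)-4-[(tert-butyldimethylsilyl)oxy]-2,2-dimethylcyclopentan-1-one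
Product: 6 (4R)-4-[(tert-butyldimethylsilyl)oxy]-2,2,6-trimethylcyclohexan-1-one (both C6 epimers)
Conditions: CH3CHN2 (1.5 equiv, dry Et2O solution from N-ethyl-N-nitrosourea and aq. KOH, 0 °C), Sc(OTf)3 (5 mol%), toluene, −78 → −40 °C
Reagents that add atoms: diazoethane, CC=[N+]=[N-]
Why: Sc(OTf)3 activates the carbonyl of 5, the nucleophilic carbon of diazoethane adds to give a β-diazonium alkoxide, and antiperiplanar 1,2-shift of the ring CH2 with loss of N2 enlarges the five-membered ring to the six-membered ketone in one operation. The closest known reaction type is the Lewis-acid-catalysed diazoalkane homologation of cycloalkanones (Büchner–Curtius–Schlotterbeck reaction, a Tiffeneau–Demjanov-type ring expansion). No ring is closed: the existing ring grows by one carbon through the 1,2-alkyl shift, and the inserted CH(CH3) carbon becomes C6 of 6, which is C5 of the carotenoid with its methyl C18. The new stereocentre at C6 is not controlled and need not be, because it is epimerisable and becomes sp2 in step 5, while the silyloxy stereocentre is remote from the reacting bonds and is retained. The step needs migration of the methylene and not of the quaternary carbon, which the gem-dimethyl group should secure sterically since the less substituted α-carbon migrates in Lewis-acid-promoted diazoalkane insertions, and it needs a single insertion, which is secured because 6 is flanked by a quaternary and a tertiary α-carbon and is much less electrophilic than 5.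

Step 5
Reactants: 6 (4R)-4-[(tert-butyldimethylsilyl)oxy]-2,2,6-trimethylcyclohexan-1-one
Product: 8 (4R)-4-[(tert-butyldimethylsilyl)oxy]-2,6,6-trimethylcyclohex-1-en-1-yl trifluoromethanesulfonate, via lithium enolate 7 (not isolated)
Conditions: LiN(i-Pr)2 (LDA), THF, −78 → 0 °C; then PhNTf2, −78 °C → rt; aq. NH4Cl
Reagents that add atoms: lithium diisopropylamide, [Li+].CC(C)[N-]C(C)C (lithium present only in 7); N-phenylbis(trifluoromethanesulfonimide), O=S(=O)(N(c1ccccc1)S(=O)(=O)C(F)(F)F)C(F)(F)F
Why: Deprotonation can occur only at the single α-CH, so both epimers of 6 converge on one tetrasubstituted enolate, which is O-sulfonylated to the enol triflate with the epimeric centre erased.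

Step 6
Reactants: 8 (4R)-4-[(tert-butyldimethylsilyl)oxy]-2,6,6-trimethylcyclohex-1-en-1-yl trifluoromethanesulfonate; 9 (2E)-3-methylpent-2-en-4-yn-1-ol
Product: 10 (2E)-5-[(4R)-4-[(tert-butyldimethylsilyl)oxy]-2,6,6-trimethylcyclohex-1-en-1-yl]-3-methylpent-2-en-4-yn-1-ol
Conditions: Pd(PPh3)4 (5 mol%), CuI (10 mol%), i-Pr2NH, DMF, rt
Reagents that add atoms: none
Why: Sonogashira coupling (oxidative addition of the vinyl triflate to zerovalent palladium, transmetallation from the copper acetylide) forms the C6–C7 bond, and the 9E geometry comes unchanged from 9.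

Step 7
Reactants: 10 (2E)-5-[(4R)-4-[(tert-butyldimethylsilyl)oxy]-2,6,6-trimethylcyclohex-1-en-1-yl]-3-methylpent-2-en-4-yn-1-ol
Product: 11 (2E)-5-[(4R)-4-[(tert-butyldimethylsilyl)oxy]-2,6,6-trimethylcyclohex-1-en-1-yl]-3-methylpent-2-en-4-yn-1-yl acetate
Conditions: Ac2O, pyridine, DMAP (cat.), CH2Cl2, 0 °C → rt
Reagents that add atoms: acetic anhydride, CC(=O)OC(C)=O
Why: DMAP-catalysed acetylation removes the only hydroxyl that could otherwise direct the vanadium catalyst of step 9 to the C9=C10 bond.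

Step 8
Reactants: 11 (2E)-5-[(4R)-4-[(tert-butyldimethylsilyl)oxy]-2,6,6-trimethylcyclohex-1-en-1-yl]-3-methylpent-2-en-4-yn-1-yl acetate
Product: 12 (2E)-5-[(4R)-4-hydroxy-2,6,6-trimethylcyclohex-1-en-1-yl]-3-methylpent-2-en-4-yn-1-yl acetate
Conditions: HF·pyridine, THF/pyridine, 0 °C → rt
Reagents that add atoms: none
Why: Fluoride-mediated desilylation frees the C3 hydroxyl under conditions that should leave the allylic acetate and the enyne untouched.

Step 9
Reactants: 12 (2E)-5-[(4R)-4-hydroxy-2,6,6-trimethylcyclohex-1-en-1-yl]-3-methylpent-2-en-4-yn-1-yl acetate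
Product: 13 (2E)-5-[(1S,4S,6S)-4-hydroxy-2,2,6-trimethyl-7-oxabicyclo[4.1.0]heptan-1-yl]-3-methylpent-2-en-4-yn-1-yl acetate
Conditions: VO(acac)2 (5 mol%), t-BuOOH (1.5 equiv), toluene, 0 °C → rt
Reagents that add atoms: tert-butyl hydroperoxide, CC(C)(C)OO
Why: Hydroxyl-directed vanadium-catalysed epoxidation delivers oxygen to the C5=C6 bond from the face of the homoallylic C3–OH, setting C5 and C6 as the syn epoxide, while the acetylated C9=C10 bond has no directing group.

Step 10
Reactants: 13 (2E)-5-[(1S,4S,6S)-4-hydroxy-2,2,6-trimethyl-7-oxabicyclo[4.1.0]heptan-1-yl]-3-methylpent-2-en-4-yn-1-yl acetate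
Product: 14 (2E)-3-methyl-5-[(1S,2R,4S)-1,2,4-trihydroxy-2,6,6-trimethylcyclohexyl]pent-2-en-4-yn-1-yl acetate
Conditions: 5% aq. HClO4, THF, 0 °C → rt
Reagents that add atoms: water, O
Why: Acid-catalysed epoxide hydrolysis under the Fürst–Plattner rule: water should attack tertiary C5 (positive charge at C6 is disfavoured by the alkynyl group) from the face opposite the oxirane, inverting C5 and retaining C6 to give the trans-diaxial 5,6-diol.

Step 11
Reactants: 14 (2E)-3-methyl-5-[(1S,2R,4S)-1,2,4-trihydroxy-2,6,6-trimethylcyclohexyl]pent-2-en-4-yn-1-yl acetate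
Product: 15 (1R,2R,4S)-1-[(1E,3E)-5-hydroxy-3-methylpenta-1,3-dien-1-yl]-2,6,6-trimethylcyclohexane-1,2,4-triol
Conditions: NaAlH2(OCH2CH2OCH3)2 (Red-Al, 6 equiv), THF, 0 °C → rt; aq. Rochelle salt
Reagents that add atoms: none
Why: Alkoxide-directed trans-hydroalumination of the propargylic alcohol followed by protonolysis should give the 7E alkene while the acetate is reduced off in the same operation, and no stereocentre changes.

Step 12
Reactants: 15 (1R,2R,4S)-1-[(1E,3E)-5-hydroxy-3-methylpenta-1,3-dien-1-yl]-2,6,6-trimethylcyclohexane-1,2,4-triol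
Product: 17 [(2E,4E)-3-methyl-5-[(1R,2R,4S)-1,2,4-trihydroxy-2,6,6-trimethylcyclohexyl]penta-2,4-dien-1-yl]triphenylphosphonium bromide, via allylic bromide 16 (not isolated)
Conditions: NBS, Me2S, CH2Cl2, −20 → 0 °C; then PPh3, CH2Cl2/MeCN, rt
Reagents that add atoms: N-bromosuccinimide, O=C1CCC(=O)N1Br; triphenylphosphine, c1ccc(cc1)P(c1ccccc1)c1ccccc1
Why: Corey–Kim bromination converts only the primary allylic hydroxyl under non-acidic conditions that spare the ionisable tertiary C6–OH, and SN2 displacement by PPh3 gives the Wittig salt with the 9E geometry retained.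

Step 13
Reactants: 17 [(2E,4E)-3-methyl-5-[(1R,2R,4S)-1,2,4-trihydroxy-2,6,6-trimethylcyclohexyl]penta-2,4-dien-1-yl]triphenylphosphonium bromide; 18 (2E,4E,6E)-2,7-dimethylocta-2,4,6-trienedial
Product: 19 (2E,4E,6E,8E,10E,12E)-2,7,11-trimethyl-13-[(1R,2R,4S)-1,2,4-trihydroxy-2,6,6-trimethylcyclohexyl]trideca-2,4,6,8,10,12-hexaenal
Conditions: 18 (3 equiv, excess recovered), NaOMe, MeOH/CH2Cl2, 0 °C → rt; then reflux in EtOAc (Z → E)
Reagents that add atoms: none
Why: Wittig olefination of the allylic ylide with an excess of the symmetrical dialdehyde should stop at the mono-adduct, the free hydroxyls being tolerated, and the E/Z mixture at the new C11=C12 bond is isomerised thermally to all-E as is usual for such polyenes.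

Step 14
Reactants: 19 (2E,4E,6E,8E,10E,12E)-2,7,11-trimethyl-13-[(1R,2R,4S)-1,2,4-trihydroxy-2,6,6-trimethylcyclohexyl]trideca-2,4,6,8,10,12-hexaenal
Product: 20 (2E,4E,6E,8E,10E)-11-[(2R,6S,7aR)-6-hydroxy-4,4,7a-trimethyl-2,4,5,6,7,7a-hexahydro-1-benzofuran-2-yl]-2,7-dimethyldodeca-2,4,6,8,10-pentaenal
Conditions: camphor-10-sulfonic acid (5 mol%), CH2Cl2, −20 → 0 °C; Et3N quench; chromatographic removal of the 8S epimer
Reagents that add atoms: none
Why: Acid-catalysed cyclodehydration of a mono-allylic diol (intramolecular allylic etherification with transposition, the diol counterpart of the epoxide–furanoid rearrangement): the tertiary polyene-conjugated C6–OH ionises, O5 closes on C8 to form the five-membered ring and the C6=C7 bond, C5 keeps its configuration, and C8 is set by attack of the axial O5 on its own face of the E-configured C7–C8 unit, which should favour 8R but not exclusively.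

Step 15
Reactants: 20 (2E,4E,6E,8E,10E)-11-[(2R,6S,7aR)-6-hydroxy-4,4,7a-trimethyl-2,4,5,6,7,7a-hexahydro-1-benzofuran-2-yl]-2,7-dimethyldodeca-2,4,6,8,10-pentaenal; 17 [(2E,4E)-3-methyl-5-[(1R,2R,4S)-1,2,4-trihydroxy-2,6,6-trimethylcyclohexyl]penta-2,4-dien-1-yl]triphenylphosphonium bromide
Product: 21 (3S,5R,6R,3'S,5'R,8'R)-5',8'-epoxy-5,6,5',8'-tetrahydro-β,β-carotene-3,5,6,3'-tetrol
Conditions: 17 (1.3 equiv), NaOMe, MeOH/CH2Cl2, 0 °C → rt; then reflux in EtOH (Z → E), crystallisation
Reagents that add atoms: none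
Why: A second Wittig olefination joins the furanoid aldehyde to a second equivalent of the same ylide, no protecting group remains to be removed, the stereocentres of both ends are untouched by the basic conditions, and thermal isomerisation should give the all-E target.

**Compound list**

1 | 2,2-dimethylcyclopentan-1-one | CC1(C)CCCC1=O | starting material
2 | 5,5-dimethylcyclopent-2-en-1-one | CC1(C)CC=CC1=O | intermediate
3 | (4S)-2,2-dimethyl-4-(4,4,5,5-tetramethyl-1,3,2-dioxaborolan-2-yl)cyclopentan-1-one | CC1(C)C[C@H](B2OC(C)(C)C(C)(C)O2)CC1=O | intermediate (not isolated)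
4 | (4S)-4-hydroxy-2,2-dimethylcyclopentan-1-one | CC1(C)C[C@H](O)CC1=O | intermediate
5 | (4S)-4-[(tert-butyldimethylsilyl)oxy]-2,2-dimethylcyclopentan-1-one | CC1(C)C[C@H](O[Si](C)(C)C(C)(C)C)CC1=O | intermediate
6 | (4R)-4-[(tert-butyldimethylsilyl)oxy]-2,2,6-trimethylcyclohexan-1-one (both C6 epimers) | CC1C[C@@H](O[Si](C)(C)C(C)(C)C)CC(C)(C)C1=O | intermediate
7 | lithium (4R)-4-[(tert-butyldimethylsilyl)oxy]-2,6,6-trimethylcyclohex-1-en-1-olate | [Li+].CC1=C([O-])C(C)(C)C[C@H](O[Si](C)(C)C(C)(C)C)C1 | intermediate (not isolated)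
8 | (4R)-4-[(tert-butyldimethylsilyl)oxy]-2,6,6-trimethylcyclohex-1-en-1-yl trifluoromethanesulfonate | CC1=C(OS(=O)(=O)C(F)(F)F)C(C)(C)C[C@H](O[Si](C)(C)C(C)(C)C)C1 | intermediate
9 | (2E)-3-methylpent-2-en-4-yn-1-ol | C#C/C(C)=C/CO | starting material
10 | (2E)-5-[(4R)-4-[(tert-butyldimethylsilyl)oxy]-2,6,6-trimethylcyclohex-1-en-1-yl]-3-methylpent-2-en-4-yn-1-ol | CC1=C(C#C/C(C)=C/CO)C(C)(C)C[C@H](O[Si](C)(C)C(C)(C)C)C1 | intermediate
11 | (2E)-5-[(4R)-4-[(tert-butyldimethylsilyl)oxy]-2,6,6-trimethylcyclohex-1-en-1-yl]-3-methylpent-2-en-4-yn-1-yl acetate | CC1=C(C#C/C(C)=C/COC(C)=O)C(C)(C)C[C@H](O[Si](C)(C)C(C)(C)C)C1 | intermediate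
12 | (2E)-5-[(4R)-4-hydroxy-2,6,6-trimethylcyclohex-1-en-1-yl]-3-methylpent-2-en-4-yn-1-yl acetate | CC1=C(C#C/C(C)=C/COC(C)=O)C(C)(C)C[C@H](O)C1 | intermediate
13 | (2E)-5-[(1S,4S,6S)-4-hydroxy-2,2,6-trimethyl-7-oxabicyclo[4.1.0]heptan-1-yl]-3-methylpent-2-en-4-yn-1-yl acetate (epoxide syn to the hydroxyl) | CC(=O)OC/C=C(C)/C#C[C@@]1(O2)C(C)(C)C[C@H](O)C[C@@]12C | intermediate
14 | (2E)-3-methyl-5-[(1S,2R,4S)-1,2,4-trihydroxy-2,6,6-trimethylcyclohexyl]pent-2-en-4-yn-1-yl acetate | CC(=O)OC/C=C(C)/C#C[C@@]1(O)C(C)(C)C[C@H](O)C[C@@]1(C)O | intermediate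
15 | (1R,2R,4S)-1-[(1E,3E)-5-hydroxy-3-methylpenta-1,3-dien-1-yl]-2,6,6-trimethylcyclohexane-1,2,4-triol | OC/C=C(C)/C=C/[C@@]1(O)C(C)(C)C[C@H](O)C[C@@]1(C)O | intermediate
16 | (1R,2R,4S)-1-[(1E,3E)-5-bromo-3-methylpenta-1,3-dien-1-yl]-2,6,6-trimethylcyclohexane-1,2,4-triol | BrC/C=C(C)/C=C/[C@@]1(O)C(C)(C)C[C@H](O)C[C@@]1(C)O | intermediate (not isolated)
17 | [(2E,4E)-3-methyl-5-[(1R,2R,4S)-1,2,4-trihydroxy-2,6,6-trimethylcyclohexyl]penta-2,4-dien-1-yl]triphenylphosphonium bromide | [Br-].c1ccccc1[P+](c1ccccc1)(c1ccccc1)C/C=C(C)/C=C/[C@@]1(O)C(C)(C)C[C@H](O)C[C@@]1(C)O | intermediate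
18 | (2E,4E,6E)-2,7-dimethylocta-2,4,6-trienedial | O=C/C(C)=C/C=C/C=C(C)/C=O | starting material
19 | (2E,4E,6E,8E,10E,12E)-2,7,11-trimethyl-13-[(1R,2R,4S)-1,2,4-trihydroxy-2,6,6-trimethylcyclohexyl]trideca-2,4,6,8,10,12-hexaenal | O=C/C(C)=C/C=C/C=C(C)/C=C/C=C(C)/C=C/[C@@]1(O)C(C)(C)C[C@H](O)C[C@@]1(C)O | intermediate
20 | (2E,4E,6E,8E,10E)-11-[(2R,6S,7aR)-6-hydroxy-4,4,7a-trimethyl-2,4,5,6,7,7a-hexahydro-1-benzofuran-2-yl]-2,7-dimethyldodeca-2,4,6,8,10-pentaenal | O=C/C(C)=C/C=C/C=C(C)/C=C/C=C(\C)[C@H]1C=C2C(C)(C)C[C@H](O)C[C@@]2(C)O1 | intermediate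
21 | (3S,5R,6R,3'S,5'R,8'R)-5',8'-epoxy-5,6,5',8'-tetrahydro-β,β-carotene-3,5,6,3'-tetrol | CC(/C=C/C=C(C)/C=C/[C@@]1(O)C(C)(C)C[C@H](O)C[C@@]1(C)O)=C\C=C\C=C(C)\C=C\C=C(/C)[C@H]1C=C2C(C)(C)C[C@H](O)C[C@@]2(C)O1 | target

**Step count.** Total: 15 steps. Longest linear sequence: 15 steps (1 to 21); the route is linear, and salt 17 is used twice (steps 13 and 15).

**Steps most likely to fail**

Step 14. After ionisation at C6 the cation may be captured by O3 (bridged 3,6-ether), lose a proton, or close on either face of C8, and the product can re-ionise under the same acid, so conversion and the C8 outcome are hard to control on a polyenal.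

Step 4. Migration of the quaternary carbon may compete, the Lewis acid may expel the β-silyloxy group, or the unstabilised diazoalkane may over-insert or form the spiro-epoxide. The fallback sets out from 5 and comes back at 6, keeping the ring enlargement but separating carbon insertion from methylation. Commercial trimethylsilyldiazomethane with BF3·OEt2 (CH2Cl2, −78 °C) should insert its bulkier carbon on the methylene side to give the α-silyl ketone F1. Dilute acid work-up protodesilylates it to (4R)-4-[(tert-butyldimethylsilyl)oxy]-2,2-dimethylcyclohexan-1-one F2. Enolate methylation (LiN(i-Pr)2, MeI, THF, −78 °C) at the only α-methylene then installs C18 and gives 6.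

Step 11. The aluminate of the hindered tertiary propargylic alcohol may react sluggishly or expel the C6 oxygen in an SN2' sense (allene formation), or the diene may be over-reduced. The fallback sets out from 14 and comes back at 15, using a metal-catalysed trans-hydrosilylation in place of hydride. [Cp*Ru(MeCN)3]PF6 (cat.) with benzyldimethylsilane (CH2Cl2, rt) should add H and Si trans across the alkyne to give the vinylsilane F3. Protodesilylation (TBAF, CuI, THF) gives the (2E,4E)-dienyl acetate F4. Methanolysis (K2CO3, MeOH) gives 15.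

**Further compounds**

F1 | step 4 | (4S)-4-[(tert-butyldimethylsilyl)oxy]-2,2-dimethyl-6-(trimethylsilyl)cyclohexan-1-one (both C6 epimers) | CC1(C)C[C@H](O[Si](C)(C)C(C)(C)C)CC([Si](C)(C)C)C1=O
F2 | step 4 | (4R)-4-[(tert-butyldimethylsilyl)oxy]-2,2-dimethylcyclohexan-1-one | CC1(C)C[C@H](O[Si](C)(C)C(C)(C)C)CCC1=O
F3 | step 11 | (2E,4Z)-4-[benzyl(dimethyl)silyl]-3-methyl-5-[(1R,2R,4S)-1,2,4-trihydroxy-2,6,6-trimethylcyclohexyl]penta-2,4-dien-1-yl acetate | CC(=O)OC/C=C(C)/C(=C/[C@@]1(O)C(C)(C)C[C@H](O)C[C@@]1(C)O)[Si](C)(C)Cc1ccccc1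
F4 | step 11 | (2E,4E)-3-methyl-5-[(1R,2R,4S)-1,2,4-trihydroxy-2,6,6-trimethylcyclohexyl]penta-2,4-dien-1-yl acetate | CC(=O)OC/C=C(C)/C=C/[C@@]1(O)C(C)(C)C[C@H](O)C[C@@]1(C)O
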